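Start from the red run. It stands at 70 °C, the temperature of alpha, and its substrate reads 83% and then 21% between 1.33 min and 15.0 min, a slope, as read, of 0.101 min⁻¹. Violet and green stand at 1.67 in rate for 1.45 in loading, so the rate is taken as roughly in step with precatalyst.

| flask | substrate | coupling partner | precatalyst | temperature | remark | time |
|---|---|---|---|---|---|---|
| green | 20 mM | 1.5 equiv | 7.6 mol% | 55 °C | run made earlier |  |
| red | 20 mM | 1.5 equiv | 5.1 mol% | 70 °C | run made earlier |  |
| violet | 20 mM | 1.5 equiv | 11 mol% | 55 °C | run made earlier |  |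
| zeta | 20 mM (in portions, 3, over 15 min) | 1.50 equiv | 7.6 mol% | 70 °C | first portion at the start, last at 15 min | 20 min |
| alpha | 20 mM | 1.50 equiv | 7.6 mol% | 70 °C | everything together at the start | 20 min |
| delta | 20 mM | 1.50 equiv (fed, over 15 min) | 7.6 mol% |  | the addition at 30 °C, then warmed to 70 °C; the feed brings no volume worth counting | 20 min |
| eta | 20 mM | 1.50 equiv (fed, over 15 min) | 7.6 mol% | 70 °C | all else is in the flask from the start; the feed brings no volume worth counting | 20 min |

| run | time / min | target / % | substrate / % |
|---|---|---|---|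
| green | 2.00 | 8 | 85 |
| green | 6.00 | 29 | 67 |
| green | 12.0 | 49 | 43 |
| green | 15.0 | 54 | 37 |
| green | 25.0 | 73 | 18 |
| red | 1.33 | 15 | 83 |
| red | 2.50 | 24 | 71 |
| red | 5.00 | 45 | 55 |
| red | 8.00 | 54 | 45 |
| red | 15.0 | 75 | 21 |
| violet | 6.00 | 37 | 51 |
| violet | 12.0 | 55 | 30 |
| violet | 20.0 | 77 | 15 |
| violet | 25.0 | 82 | 6 |
| violet | 30.0 | 92 | 2 |

(scatter of a reading: 2 percentage points)

1. the best flask by amount of target, in percent of the substrate charged; "all alike" if 1.5 percentage points covers them all (zeta / alpha / delta / eta / all alike)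
2. amount of target at the end, in percent of the substrate charged, zeta
3. amount of target at the end, in percent of the substrate charged, alpha
4. amount of target at the end, in percent of the substrate charged, delta
5. amount of target at the end, in percent of the substrate charged, eta

Scaling red to 7.6 mol% gives 0.150 min⁻¹: the hot clock constant, the fraction of remaining substrate consumed per minute at 70 °C with partner fully present, a pseudo-first-order constant. Target as a fraction of the charge is then one minus exp(−constant × counted minutes).

In alpha, target leaves zero with that slope and crosses substrate at 4.63 min. It then bends towards the charge, reaching 95.0% at 20 min.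

The other flasks differ in which minutes count. Zeta's portions get 20 min, 12.5 min and 5.00 min. In eta, partner fed steadily is assumed to count for half of each feed minute, which also gives 12.5 min. Delta gets 5.00 min hot. Its cold minutes are left off, as a choice of this reckoning: green, at the same loading, slopes at 0.0675 min⁻¹, less than the hot constant already at 55 °C, and the addition runs at 30 °C.

| flask | target reckoned |
|---|---|
| alpha | 95.0% |
| eta | 84.6% |
| zeta | 77.5% |
| delta | 52.7% |

Alpha comes out best.

The forecast named alpha, with 78% for zeta, 93% for alpha, 62% for delta and 90% for eta, its delta standing higher than the reckoning here and resting on “about 19% converts cold, then only 5 min hot”.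

The flasks give 78.5% for zeta, 94.8% for alpha, 52.8% for delta and 83.1% for eta, with alpha best.

    substrate + free catalyst → catalyst intermediate A (k = 43.0 L mol⁻¹ s⁻¹, Ea = 41.0 kJ mol⁻¹)
    catalyst intermediate A ⇌ catalyst intermediate B (K = 0.560, k = 0.330 s⁻¹, Ea = 74.0 kJ mol⁻¹, ΔH = −42.0 kJ mol⁻¹)
    coupling partner + catalyst intermediate B ⇌ catalyst intermediate C (K = 20.0 L mol⁻¹, k = 410 L mol⁻¹ s⁻¹, Ea = 46.0 kJ mol⁻¹, ΔH = −5.00 kJ mol⁻¹)
    catalyst intermediate C ⇌ released group + catalyst intermediate D (K = 0.00700 M, k = 15.0 s⁻¹, Ea = 81.0 kJ mol⁻¹, ΔH = 12.0 kJ mol⁻¹)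
    catalyst intermediate D ⇌ catalyst intermediate E (K = 18.0, k = 0.240 s⁻¹, Ea = 80.0 kJ mol⁻¹, ΔH = −44.0 kJ mol⁻¹)
    catalyst intermediate E → free catalyst + target (k = 14.0 s⁻¹, Ea = 84.0 kJ mol⁻¹)
    precatalyst ⇌ free catalyst (K = 0.170, k = 0.0660 s⁻¹, Ea = 95.0 kJ mol⁻¹, ΔH = −55.0 kJ mol⁻¹)
    (constants at 70 °C)

In delta, the half-life of substrate by the first step is 5.0 min at 20.0 min, beside the reckoned 4.63 min and the 5.00 min of hot time. The forward half-life of catalyst intermediate A there is 2.1 s at 16.4 min, far shorter, and half of the turnover of that step in delta up to the end is done by 16.5 min. In zeta the clock constant leaves 22.5% of the charge not yet target at 20.0 min, and the flask holds substrate at 16.1% beside target at 78.5%.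

(The earlier runs and the new flask were generated by integration on assumed constants, and the scatter is random.)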